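The route rests on cutting the bond between C2 of the 3-methyl-dihydropyran ring and the first diene carbon. C2 carries both ring oxygen O1 and the diene, so it is an allylic carbinol carbon in disguise, and the O1–C9a bond to the tropolone is a vinylogous ester linkage. The key step is therefore a ligand-controlled Ni/Cr (Nozaki–Hiyama–Kishi) addition of an open-chain (E,E)-iododienol to an α-methyl aldehyde, each carrying a 6-methoxytropone: it forms the C–C bond and sets C2. Neither pyran ring exists in the precursor; both close afterwards in one alkoxide addition–elimination that expels the two tropone methoxy groups, before fluoride unveils the tropolones.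

Key step: step 14

Remarks on the chemistry (assumptions)
- Tropolone C=O/OH tautomers are one compound; target 26 is written in the tautomeric form of the target SMILES, although the ethers 7–25 fix the carbonyl on the neighbouring carbon.
- In step 5 the O-alkylation of tropolone 6 is taken to occur mainly at the oxygen remote from the 6-methoxy group (see Why); the minor regioisomeric ether would be removed by chromatography.
- Ar = 7-methoxy-2-methyl-5-oxo-4-[2-(trimethylsilyl)ethoxy]cyclohepta-1,3,6-trien-1-yl (the protected tropone, bonded through the former C–Br carbon).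
- L* = a chiral oxazoline–sulfonamide ligand of the type used for asymmetric Ni/Cr couplings, e.g. N-[2-(4-isopropyl-4,5-dihydrooxazol-2-yl)-6-methylphenyl]methanesulfonamide, in the antipode that directs Si-face addition; this would be fixed by a test run on 3-phenylpropanal.
- Compounds 3–5 are racemic; their stereocentres vanish in step 4.
- Step 12 builds two molecules of acetylene into each molecule of 18.

Step 1
Reactants: 1 2-methylanisole
Product: 2 1-methoxy-2-methylcyclohexa-1,4-diene
Conditions: Li, NH3(l), THF, t-BuOH, −78 to −33 °C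
Reagents that add atoms: none
Why: Birch reduction protonates ortho and meta to the methoxy group, so both OMe and Me should end on the same tetrasubstituted enol-ether double bond of the 2,5-dihydroarene.

Step 2
Reactants: 2 1-methoxy-2-methylcyclohexa-1,4-diene
Product: 3 7,7-dibromo-1-methoxy-6-methylbicyclo[4.1.0]hept-3-ene
Conditions: CHBr3, KOt-Bu, pentane, −20 to 0 °C; used cold and without delay
Reagents that add atoms: bromoform BrC(Br)Br
Why: Electrophilic dibromocarbene should add ([2+1] cyclopropanation) to the electron-rich enol-ether alkene in preference to the plain cis-alkene, the cis ring fusion being inherent.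

Step 3
Reactants: 3 7,7-dibromo-1-methoxy-6-methylbicyclo[4.1.0]hept-3-ene
Product: 4 7,7-dibromo-1-methoxy-6-methylbicyclo[4.1.0]heptane-3,4-diol
Conditions: OsO4 (2 mol%), NMO, acetone/H2O, 0 °C
Reagents that add atoms: N-methylmorpholine N-oxide C[N+]1([O-])CCOCC1; water O
Why: Upjohn syn-dihydroxylation of the remaining alkene should occur on the face opposite the CBr2 bridge, and the diol configuration is of no consequence because both carbinols are oxidised next.

Step 4
Reactants: 4 7,7-dibromo-1-methoxy-6-methylbicyclo[4.1.0]heptane-3,4-diol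
Product: 6 5-bromo-2-hydroxy-6-methoxy-4-methylcyclohepta-2,4,6-trien-1-one, via dione 5 (not isolated)
Conditions: TFAA, DMSO, CH2Cl2, −78 °C; then Et3N, −78 °C to rt
Reagents that add atoms: none
Why: Swern-type oxidation gives the 1,2-dione, whose enol should trigger electrocyclic opening of the gem-dibromocyclopropane with loss of HBr and tautomerise to the tropolone (the known gem-dihalocyclopropane-to-tropolone ring expansion), leaving Br on the former carbene carbon between the retained OMe and Me.

Step 5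
Reactants: 6 5-bromo-2-hydroxy-6-methoxy-4-methylcyclohepta-2,4,6-trien-1-one
Product: 7 5-bromo-6-methoxy-4-methyl-2-[2-(trimethylsilyl)ethoxy]cyclohepta-2,4,6-trien-1-one
Conditions: Me3SiCH2CH2OH, PPh3, DIAD, THF, 0 °C to rt
Reagents that add atoms: 2-(trimethylsilyl)ethanol C[Si](C)(C)CCO
Why: Mitsunobu O-alkylation of the acidic tropolone should favour the oxygen remote from the 6-OMe group, because the other carbonyl is a vinylogous ester carbonyl and holds less of the anionic charge (the same logic that sends O-alkylation of acetoacetate to the ketone oxygen).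

Step 6
Reactants: 7 5-bromo-6-methoxy-4-methyl-2-[2-(trimethylsilyl)ethoxy]cyclohepta-2,4,6-trien-1-one; 8 [2-(1,3-dioxolan-2-yl)ethyl]zinc bromide (commercial THF solution)
Product: 9 5-[2-(1,3-dioxolan-2-yl)ethyl]-6-methoxy-4-methyl-2-[2-(trimethylsilyl)ethoxy]cyclohepta-2,4,6-trien-1-one
Conditions: Pd(OAc)2 (5 mol%), SPhos (10 mol%), THF, 50 °C
Reagents that add atoms: none
Why: Negishi sp3–sp2 coupling with a bulky biarylphosphine should tolerate the di-ortho-substituted bromide, and the alkylzinc is inert toward the tropone carbonyl and its vinylogous ether groups.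

Step 7
Reactants: 9 5-[2-(1,3-dioxolan-2-yl)ethyl]-6-methoxy-4-methyl-2-[2-(trimethylsilyl)ethoxy]cyclohepta-2,4,6-trien-1-one
Product: 10 3-Ar-propanal
Conditions: 1 M HCl, THF, rt
Reagents that add atoms: water O
Why: Acid-catalysed acetal hydrolysis should free the aldehyde at room temperature, whereas alkoxytropones, being aromatic vinylogous esters, need hot acid to hydrolyse.

Step 8
Reactants: 11 (S)-3-bromo-2-methylpropan-1-ol
Product: 12 (S)-(3-bromo-2-methylpropoxy)(tert-butyl)dimethylsilane
Conditions: TBSCl, imidazole, CH2Cl2, 0 °C to rt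
Reagents that add atoms: tert-butyldimethylsilyl chloride CC(C)(C)[Si](C)(C)Cl
Why: Standard silylation of the primary alcohol protects it for zinc insertion and leaves the stereocentre untouched.

Step 9
Reactants: 12 (S)-(3-bromo-2-methylpropoxy)(tert-butyl)dimethylsilane; 7 5-bromo-6-methoxy-4-methyl-2-[2-(trimethylsilyl)ethoxy]cyclohepta-2,4,6-trien-1-one
Product: 14 5-[(2R)-3-(tert-butyldimethylsilyloxy)-2-methylpropyl]-6-methoxy-4-methyl-2-[2-(trimethylsilyl)ethoxy]cyclohepta-2,4,6-trien-1-one, via organozinc 13 (not isolated)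
Conditions: Zn dust, I2 (5 mol%), DMA, 70 °C; then 7, Pd(OAc)2 (5 mol%), SPhos (10 mol%), THF/DMA, 50 °C
Reagents that add atoms: none
Why: Direct zinc insertion into the primary C–Br bond and Negishi coupling carry the chiral-pool methyl stereocentre (β to zinc, never metalated) into the product unchanged, the descriptor changing from S to R only through CIP priorities.

Step 10
Reactants: 14 5-[(2R)-3-(tert-butyldimethylsilyloxy)-2-methylpropyl]-6-methoxy-4-methyl-2-[2-(trimethylsilyl)ethoxy]cyclohepta-2,4,6-trien-1-one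
Product: 15 (2R)-2-methyl-3-Ar-propan-1-ol
Conditions: HF·pyridine, THF/pyridine, 0 °C to rt
Reagents that add atoms: none
Why: Buffered HF should cleave the primary TBS ether while the 2-(trimethylsilyl)ethyl ether, which needs unsolvated fluoride to fragment, stays in place.

Step 11
Reactants: 15 (2R)-2-methyl-3-Ar-propan-1-ol
Product: 16 (2R)-2-methyl-3-Ar-propanal
Conditions: Dess–Martin periodinane, CH2Cl2, 0 °C to rt; used at once
Reagents that add atoms: none
Why: Dess–Martin oxidation is non-basic, so the α-methyl stereocentre of the aldehyde should not epimerise.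

Step 12
Reactants: 17 acetylene (two molecules per molecule of 18; the second one is entered below)
Product: 18 (1E,3E)-1,4-diiodobuta-1,3-diene
Conditions: PtI4 (cat.), NaI, I2, MeOH, acetylene (1 atm, bubbled through), rt
Reagents that add atoms: iodine II; acetylene C#C (second molecule of 17)
Why: Pt(IV)/iodide-catalysed iodinative dimerisation of acetylene (trans-iodoplatination of one acetylene, insertion of a second acetylene into the vinyl–Pt bond, C–I reductive elimination, reoxidation of Pt(II) by I2) is a known preparation of this (E,E)-diiodide, so the four-carbon diene is assembled from two C2 units and one I2.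

Step 13
Reactants: 10 3-Ar-propanal; 18 (1E,3E)-1,4-diiodobuta-1,3-diene (3 equiv)
Product: 19 (3R,4E,6E)-7-iodo-1-Ar-hepta-4,6-dien-3-ol
Conditions: CrCl2, L*, Et3N (complex pre-formed), NiCl2 (cat.), THF, rt
Reagents that add atoms: none
Why: Asymmetric Nozaki–Hiyama–Kishi coupling of a trans-iodoalkene with a 3-arylpropanal, in which the chiral Cr(III) complex should direct the dienyl group to the Si face to set 3R, the excess of diiodide limiting double addition.

Step 14
Reactants: 16 (2R)-2-methyl-3-Ar-propanal; 19 (3R,4E,6E)-7-iodo-1-Ar-hepta-4,6-dien-3-ol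
Product: 20 (2R,3R,4E,6E,8R)-2-methyl-1,10-di-Ar-deca-4,6-diene-3,8-diol
Conditions: CrCl2, L*, Et3N (complex pre-formed), NiCl2 (cat.), THF/MeCN, rt
Reagents that add atoms: none
Why: Ni(0) inserts into the C–I bond of 19, the dienyl group passes to Cr(III), and the dienylchromium(III) species held in the chiral oxazoline–sulfonamide complex adds to the aldehyde carbon of 16 (asymmetric Nozaki–Hiyama–Kishi coupling). The closest precedent is the ligand-controlled Ni/Cr coupling of trans-iodoalkenes with 3-arylpropanals and α-branched aldehydes. No ring is closed here; both pyran rings form in step 15. The new carbinol centre (3R, later C2 of the methyl-bearing pyran) is set by the ligand, which must deliver the dienyl group to the Si face against the weak Felkin–Anh preference of the α-methyl centre, itself untouched under these non-basic conditions. The step needs chemoselectivity for the aldehyde over two tropone carbonyls and the free C8 hydroxyl, which the low basicity and aldehyde selectivity of organochromium(III) reagents should provide, and retention of the (E,E)-geometry, which is usual for trans-alkenyl iodides.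

Step 15
Reactants: 20 (2R,3R,4E,6E,8R)-2-methyl-1,10-di-Ar-deca-4,6-diene-3,8-diol
Product: 23 bis[2-(trimethylsilyl)ethyl] ether of the target, via left-ring-closed alcohol 21 (not isolated), via right-ring-closed alcohol 22 (not isolated)
Conditions: KOt-Bu (0.3 equiv), 5 Å MS, THF (0.005 M), 0 °C to rt
Reagents that add atoms: none
Why: Each alkoxide should add 6-exo-trig to the β-carbon of its own β-methoxy tropone and expel methoxide (vinylogous transetherification by addition–elimination), so both carbinol C–O bonds stay intact and 3R and 8R are carried over with retention to give the 2,3-trans pyran and the 2'R pyran.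

Step 16
Reactants: 23 bis[2-(trimethylsilyl)ethyl] ether of the target
Product: 26 target CNP0332980.1, via left-tropolone mono-ether 24 (not isolated), via right-tropolone mono-ether 25 (not isolated)
Conditions: TBAF/AcOH (1:1), THF, 0 °C to rt; pH 6 buffer work-up
Reagents that add atoms: none
Why: Fluoride attack at silicon should fragment each 2-(trimethylsilyl)ethyl ether to ethylene and the tropolonate (a leaving group close to a carboxylate) without acid, hydroxide or Pd(0), all of which could open the dienylic vinylogous-ester C–O bonds.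

Compound list
1 | 2-methylanisole | COc1ccccc1C | starting material
2 | 1-methoxy-2-methylcyclohexa-1,4-diene | COC1=C(C)CC=CC1 | intermediate
3 | 7,7-dibromo-1-methoxy-6-methylbicyclo[4.1.0]hept-3-ene (racemic, cis-fused) | CO[C@@]12CC=CC[C@]1(C)C2(Br)Br | intermediate
4 | 7,7-dibromo-1-methoxy-6-methylbicyclo[4.1.0]heptane-3,4-diol (racemic, cis-diol anti to the CBr2 bridge) | CO[C@@]12C[C@@H](O)[C@@H](O)C[C@]1(C)C2(Br)Br | intermediate
5 | 7,7-dibromo-1-methoxy-6-methylbicyclo[4.1.0]heptane-3,4-dione (racemic) | CO[C@@]12CC(=O)C(=O)C[C@]1(C)C2(Br)Br | intermediate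
6 | 5-bromo-2-hydroxy-6-methoxy-4-methylcyclohepta-2,4,6-trien-1-one | COC1=CC(=O)C(O)=CC(C)=C1Br | intermediate
7 | 5-bromo-6-methoxy-4-methyl-2-[2-(trimethylsilyl)ethoxy]cyclohepta-2,4,6-trien-1-one | COC1=CC(=O)C(OCC[Si](C)(C)C)=CC(C)=C1Br | intermediate
8 | [2-(1,3-dioxolan-2-yl)ethyl]zinc bromide | Br[Zn]CCC1OCCO1 | starting material
9 | 5-[2-(1,3-dioxolan-2-yl)ethyl]-6-methoxy-4-methyl-2-[2-(trimethylsilyl)ethoxy]cyclohepta-2,4,6-trien-1-one | COC1=CC(=O)C(OCC[Si](C)(C)C)=CC(C)=C1CCC2OCCO2 | intermediate
10 | 3-Ar-propanal | COC1=CC(=O)C(OCC[Si](C)(C)C)=CC(C)=C1CCC=O | intermediate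
11 | (S)-3-bromo-2-methylpropan-1-ol | BrC[C@@H](C)CO | starting material
12 | (S)-(3-bromo-2-methylpropoxy)(tert-butyl)dimethylsilane | BrC[C@@H](C)CO[Si](C)(C)C(C)(C)C | intermediate
13 | (S)-[3-(tert-butyldimethylsilyloxy)-2-methylpropyl]zinc bromide | Br[Zn]C[C@@H](C)CO[Si](C)(C)C(C)(C)C | intermediate
14 | 5-[(2R)-3-(tert-butyldimethylsilyloxy)-2-methylpropyl]-6-methoxy-4-methyl-2-[2-(trimethylsilyl)ethoxy]cyclohepta-2,4,6-trien-1-one | COC1=CC(=O)C(OCC[Si](C)(C)C)=CC(C)=C1C[C@@H](C)CO[Si](C)(C)C(C)(C)C | intermediate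
15 | (2R)-2-methyl-3-Ar-propan-1-ol | COC1=CC(=O)C(OCC[Si](C)(C)C)=CC(C)=C1C[C@@H](C)CO | intermediate
16 | (2R)-2-methyl-3-Ar-propanal | COC1=CC(=O)C(OCC[Si](C)(C)C)=CC(C)=C1C[C@@H](C)C=O | intermediate
17 | acetylene | C#C | starting material
18 | (1E,3E)-1,4-diiodobuta-1,3-diene | I/C=C/C=C/I | intermediate
19 | (3R,4E,6E)-7-iodo-1-Ar-hepta-4,6-dien-3-ol | COC1=CC(=O)C(OCC[Si](C)(C)C)=CC(C)=C1CC[C@@H](O)/C=C/C=C/I | intermediate
20 | (2R,3R,4E,6E,8R)-2-methyl-1,10-di-Ar-deca-4,6-diene-3,8-diol | COC1=CC(=O)C(OCC[Si](C)(C)C)=CC(C)=C1C[C@@H](C)[C@@H](O)/C=C/C=C/[C@H](O)CCC2=C(C)C=C(OCC[Si](C)(C)C)C(=O)C=C2OC | intermediate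
21 | (2R,3R)-2-[(1E,3E,5R)-5-hydroxy-7-Ar-hepta-1,3-dienyl]-3,5-dimethyl-7-[2-(trimethylsilyl)ethoxy]-3,4-dihydrocyclohepta[b]pyran-8(2H)-one (left ring closed) | CC1=C2C[C@@H](C)[C@H](/C=C/C=C/[C@H](O)CCC3=C(C)C=C(OCC[Si](C)(C)C)C(=O)C=C3OC)OC2=CC(=O)C(OCC[Si](C)(C)C)=C1 | intermediate
22 | (2R)-2-[(1E,3E,5R,6R)-5-hydroxy-6-methyl-7-Ar-hepta-1,3-dienyl]-5-methyl-7-[2-(trimethylsilyl)ethoxy]-3,4-dihydrocyclohepta[b]pyran-8(2H)-one (right ring closed) | COC1=CC(=O)C(OCC[Si](C)(C)C)=CC(C)=C1C[C@@H](C)[C@@H](O)/C=C/C=C/[C@H]2CCC3=C(C)C=C(OCC[Si](C)(C)C)C(=O)C=C3O2 | intermediate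
23 | (2R,3R)-3,5-dimethyl-2-[(1E,3E)-4-[(2R)-5-methyl-8-oxo-7-[2-(trimethylsilyl)ethoxy]-2,3,4,8-tetrahydrocyclohepta[b]pyran-2-yl]buta-1,3-dienyl]-7-[2-(trimethylsilyl)ethoxy]-3,4-dihydrocyclohepta[b]pyran-8(2H)-one | CC1=C2C[C@@H](C)[C@H](/C=C/C=C/[C@H]3CCC4=C(C)C=C(OCC[Si](C)(C)C)C(=O)C=C4O3)OC2=CC(=O)C(OCC[Si](C)(C)C)=C1 | intermediate
24 | mono-ether of the target with the left (3-methylpyran) tropolone free and the right one still as its 2-(trimethylsilyl)ethyl ether | CC1=C2C[C@@H](C)[C@H](/C=C/C=C/[C@H]3CCC4=C(C)C=C(OCC[Si](C)(C)C)C(=O)C=C4O3)OC2=CC(=O)C(O)=C1 | intermediate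
25 | mono-ether of the target with the right tropolone free and the left one still as its 2-(trimethylsilyl)ethyl ether | CC1=C2C[C@@H](C)[C@H](/C=C/C=C/[C@H]3CCC4=C(C)C=C(O)C(=O)C=C4O3)OC2=CC(=O)C(OCC[Si](C)(C)C)=C1 | intermediate
26 | (2R,3R)-8-hydroxy-2-[(1E,3E)-4-[(2R)-8-hydroxy-5-methyl-7-oxo-2,3,4,7-tetrahydrocyclohepta[b]pyran-2-yl]buta-1,3-dienyl]-3,5-dimethyl-3,4-dihydrocyclohepta[b]pyran-7(2H)-one (CNP0332980.1) | Cc1cc(=O)c(O)cc2c1C[C@@H](C)[C@H](/C=C/C=C/[C@H]1CCc3c(C)cc(=O)c(O)cc3O1)O2 | target

Total step count: 16. Longest linear sequence: 11 steps (1, 2, 3, 4, 5, 6, 7, 13, 14, 15, 16 from 2-methylanisole; the branch through steps 9–11 is equally long).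

Steps most likely to fail

1. Step 14. The Si-face delivery is mismatched with the Felkin–Anh bias of the α-methyl aldehyde, so facial selectivity may be poor; coordination of Cr or Ni by the two tropones may also slow the coupling. Fallback: setting out from 19, the right-hand ring is closed first with catalytic KOt-Bu to give (2R)-2-[(1E,3E)-4-iodobuta-1,3-dienyl]-5-methyl-7-[2-(trimethylsilyl)ethoxy]-3,4-dihydrocyclohepta[b]pyran-8(2H)-one F1. A ligand-free NiCl2/CrCl2 coupling of F1 with 16 in DMSO then gives the C5-epimeric carbinols F2, and Dess–Martin oxidation converges both on the dienone F3. Reduction with (S)-Me-CBS and catecholborane should give the 5R alcohol, the reagent control being reinforced by Felkin–Anh hydride delivery (hydride and dienyl have exchanged roles relative to the aldehyde addition). The product is 22, where the fallback rejoins the route for ring closure under the conditions of step 15.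

2. Step 13. Enantiofacial control on an aldehyde without α-substituent may be incomplete, and the product iodide may add to a second aldehyde. Fallback: setting out from 10 and 18, a ligand-free NiCl2/CrCl2 coupling in DMSO gives racemic 7-iodo-1-Ar-hepta-4,6-dien-3-ol F4. Dess–Martin oxidation gives (4E,6E)-7-iodo-1-Ar-hepta-4,6-dien-3-one F5, and Corey–Bakshi–Shibata reduction with (S)-Me-CBS and catecholborane (dienyl as the large group) should return 19 in the 3R series, where the route is rejoined.

3. Step 3. The donor-substituted gem-dibromocyclopropane may ionise and ring-open in the aqueous medium before the diol is formed, with loss of the methoxy group that is needed later as leaving group. Fallback: setting out from 2, dichlorocarbene (CHCl3, 50% NaOH, BnEt3NCl) gives the much less ionisable 7,7-dichloro-1-methoxy-6-methylbicyclo[4.1.0]hept-3-ene F6. Upjohn dihydroxylation gives 7,7-dichloro-1-methoxy-6-methylbicyclo[4.1.0]heptane-3,4-diol F7. Swern oxidation gives 7,7-dichloro-1-methoxy-6-methylbicyclo[4.1.0]heptane-3,4-dione F8, which with DBU at 40 °C should open to 5-chloro-2-hydroxy-6-methoxy-4-methylcyclohepta-2,4,6-trien-1-one F9. Mitsunobu etherification with 2-(trimethylsilyl)ethanol gives 5-chloro-6-methoxy-4-methyl-2-[2-(trimethylsilyl)ethoxy]cyclohepta-2,4,6-trien-1-one F10. Negishi couplings of F10 with 8 and with 13 under a Pd/XPhos catalyst rejoin the route at 9 and at 14.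

Further compounds
F1 | step 14 | (2R)-2-[(1E,3E)-4-iodobuta-1,3-dienyl]-5-methyl-7-[2-(trimethylsilyl)ethoxy]-3,4-dihydrocyclohepta[b]pyran-8(2H)-one | I/C=C/C=C/[C@H]1CCC2=C(C)C=C(OCC[Si](C)(C)C)C(=O)C=C2O1
F2 | step 14 | (2R)-2-[(1E,3E,6R)-5-hydroxy-6-methyl-7-Ar-hepta-1,3-dienyl]-5-methyl-7-[2-(trimethylsilyl)ethoxy]-3,4-dihydrocyclohepta[b]pyran-8(2H)-one, mixture of C5 epimers | COC1=CC(=O)C(OCC[Si](C)(C)C)=CC(C)=C1C[C@@H](C)C(O)/C=C/C=C/[C@H]2CCC3=C(C)C=C(OCC[Si](C)(C)C)C(=O)C=C3O2
F3 | step 14 | (2R)-5-methyl-2-[(1E,3E,6R)-6-methyl-5-oxo-7-Ar-hepta-1,3-dienyl]-7-[2-(trimethylsilyl)ethoxy]-3,4-dihydrocyclohepta[b]pyran-8(2H)-one | COC1=CC(=O)C(OCC[Si](C)(C)C)=CC(C)=C1C[C@@H](C)C(=O)/C=C/C=C/[C@H]2CCC3=C(C)C=C(OCC[Si](C)(C)C)C(=O)C=C3O2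
F4 | step 13 | racemic (4E,6E)-7-iodo-1-Ar-hepta-4,6-dien-3-ol | COC1=CC(=O)C(OCC[Si](C)(C)C)=CC(C)=C1CCC(O)/C=C/C=C/I
F5 | step 13 | (4E,6E)-7-iodo-1-Ar-hepta-4,6-dien-3-one | COC1=CC(=O)C(OCC[Si](C)(C)C)=CC(C)=C1CCC(=O)/C=C/C=C/I
F6 | step 3 | 7,7-dichloro-1-methoxy-6-methylbicyclo[4.1.0]hept-3-ene (racemic) | CO[C@@]12CC=CC[C@]1(C)C2(Cl)Cl
F7 | step 3 | 7,7-dichloro-1-methoxy-6-methylbicyclo[4.1.0]heptane-3,4-diol (racemic) | CO[C@@]12C[C@@H](O)[C@@H](O)C[C@]1(C)C2(Cl)Cl
F8 | step 3 | 7,7-dichloro-1-methoxy-6-methylbicyclo[4.1.0]heptane-3,4-dione (racemic) | CO[C@@]12CC(=O)C(=O)C[C@]1(C)C2(Cl)Cl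
F9 | step 3 | 5-chloro-2-hydroxy-6-methoxy-4-methylcyclohepta-2,4,6-trien-1-one | COC1=CC(=O)C(O)=CC(C)=C1Cl
F10 | step 3 | 5-chloro-6-methoxy-4-methyl-2-[2-(trimethylsilyl)ethoxy]cyclohepta-2,4,6-trien-1-one | COC1=CC(=O)C(OCC[Si](C)(C)C)=CC(C)=C1Cl
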